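**Retrosynthetic overview**

1. Target 37 ⇐ pentacyclic 12‑ketone 35 (C12 reduction, then fluoride removal of the C13 silyl ether and the C7 ester).
2. 35 ⇐ seco‑B keto ester 33 by breaking C9–C10 and the lactone O–C19 bond: a SmI2 ketyl–enone cyclization with in‑situ lactonization closes ring B. This works because C10 of rings A/B carries the lactone oxygen (so it can come from a ketone), C9 lies β to the C12 carbinol (a C9=C11–C12=O enone in ring C), and the C19 carboxyl on C4 is syn‑axial to the C10 oxygen.
3. 33 ⇐ ring D by a gold(I) Conia‑ene closure (C13–C16) after oxygenation of C12/C13 in ring C; the C8 quaternary centre and C6 come from an Ireland–Claisen rearrangement (C6–C8) of ester 20.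
4. 20 ⇐ ring‑A acid 14 (desymmetrized cyclohexadiene diol, two cuprate additions, C5 alkylation) + ring‑C alcohol 19 (Stork–Danheiser alkylation, CBS reduction).
5. Ring order: A and C come with the fragments, D is closed in step 23, and B is the last carbocycle, closed in step 25 together with the γ‑lactone bridge.

Key step: step 25

Remark: gibberellane numbering is used for all fragments; α is the face of the 19,10‑lactone and β the face of H‑5 and H‑9. The target is read from its SMILES as the 2β,3β,12α,13‑tetrahydroxy‑16‑ene C19 7‑acid.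
Remark: compounds 26–28 are carried as mixtures of C13 epimers, because C13 becomes sp2 in step 22; their SMILES are written without configuration at C13.

**Route**

Step 1
Reactants: 1 cyclohexa‑1,4‑diene
Product: 2 cis‑cyclohex‑4‑ene‑1,2‑diol (meso)
Conditions: OsO4 (1 mol%), NMO (0.8 equiv), acetone/H2O, 0 °C, diene in excess
Reagents that add atoms: N‑methylmorpholine N‑oxide C[N+]1([O-])CCOCC1; water O
Why: Upjohn syn‑dihydroxylation of one of the two equivalent alkenes should give the meso cis‑diol, the excess of diene limiting tetrol formation.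

Step 2
Reactants: 2 cis‑cyclohex‑4‑ene‑1,2‑diol
Product: 3 cis‑4,5‑(isopropylidenedioxy)cyclohexene (meso acetonide)
Conditions: 2,2‑dimethoxypropane, TsOH (cat.), acetone, rt
Reagents that add atoms: 2,2‑dimethoxypropane COC(C)(C)OC
Why: Acid‑catalysed transketalization of a cis‑1,2‑diol to its acetonide is routine and keeps the alkene untouched.

Step 3
Reactants: 3 meso acetonide
Product: 4 meso epoxide of 3 with the oxirane anti to the dioxolane
Conditions: mCPBA, NaHCO3, CH2Cl2, 0 °C
Reagents that add atoms: 3‑chloroperoxybenzoic acid OOC(=O)c1cccc(Cl)c1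
Why: Prilezhaev epoxidation should occur on the convex face anti to the dioxolane and gives a meso epoxide, whose carbinol centre is oxidized away in step 5 in any case.

Step 4
Reactants: 4 meso epoxide
Product: 5 (1S,4R,5S)‑4,5‑(isopropylidenedioxy)cyclohex‑2‑en‑1‑ol
Conditions: lithium amide from (S)‑2‑(pyrrolidin‑1‑ylmethyl)pyrrolidine and n‑BuLi, THF, 0 °C → rt
Reagents that add atoms: none
Why: Enantioselective β‑deprotonation and rearrangement of a meso epoxide by a chiral lithium amide removes one of the two enantiotopic syn β‑hydrogens; by analogy with cyclohexene oxide, which this base is known to convert into the (S)‑allylic alcohol, the (1S) carbinol is expected, and this fixes the absolute configuration of the two acetonide carbons (later C2 and C3).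

Step 5
Reactants: 5 allylic alcohol
Product: 6 (4R,5S)‑4,5‑(isopropylidenedioxy)cyclohex‑2‑en‑1‑one
Conditions: Dess–Martin periodinane, NaHCO3, CH2Cl2, rt
Reagents that add atoms: none
Why: Dess–Martin oxidation of a secondary allylic alcohol under buffered, non‑basic conditions should give the enone without β‑elimination of the γ‑oxygen.

Step 6
Reactants: 6 enone
Product: 8 (4R,5S)‑3‑methyl‑4,5‑(isopropylidenedioxy)cyclohex‑2‑en‑1‑one, via silyl enol ether 7 (not isolated)
Conditions: Me2CuLi, TMSCl, THF, −78 °C; then Pd(OAc)2, MeCN, rt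
Reagents that add atoms: lithium dimethylcuprate [Li+].C[Cu-]C
Why: TMSCl‑accelerated cuprate conjugate addition followed by Saegusa oxidation of the crude silyl enol ether re‑forms the enone with the methyl group (C18) on the β‑carbon (C4); the transient methyl‑bearing stereocentre is erased.

Step 7
Reactants: 8 β‑methyl enone
Product: 9 ring‑A trimethylsilyl enol ether (C10–OTMS, C5=C10; 4β‑methyl, 4α‑vinyl; 2β,3β‑acetonide)
Conditions: vinylmagnesium bromide, CuBr·SMe2 (10 mol%), TMSCl, DMPU, THF, −78 °C
Reagents that add atoms: vinylmagnesium bromide C=C[Mg]Br; chlorotrimethylsilane C[Si](C)(C)Cl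
Why: Copper‑catalysed conjugate addition to the β,β‑disubstituted enone should occur anti to the adjacent C3 oxygen of the acetonide, so the vinyl group (the later C19) enters α and the methyl ends β, setting the C4 quaternary centre; the enolate is trapped regiospecifically at C5/C10.

Step 8
Reactants: 9 silyl enol ether
Product: 11 ring‑A keto ester (C10 ketone; 5α‑CH2CO2Me, 5β‑H; 4β‑methyl, 4α‑vinyl; 2β,3β‑acetonide), via lithium enolate 10 (not isolated)
Conditions: MeLi, THF, 0 °C; methyl bromoacetate, DMPU, −78 → 0 °C; then DBU (cat.), CH2Cl2, rt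
Reagents that add atoms: methyl bromoacetate COC(=O)CBr
Why: The regiodefined lithium enolate released by MeLi is alkylated at C5 with a reactive α‑halo ester, and C5 is then set under thermodynamic control: the α (equatorial) side chain, trans to the C4 methyl, avoids the syn‑axial C3 oxygen and is the more stable epimer.

Step 9
Reactants: 11 keto ester
Product: 12 C10 ethylene ketal of 11
Conditions: 1,2‑bis(trimethylsilyloxy)ethane, TMSOTf (cat.), CH2Cl2, −78 → −20 °C
Reagents that add atoms: 1,2‑bis(trimethylsilyloxy)ethane C[Si](C)(C)OCCO[Si](C)(C)C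
Why: Aprotic TMSOTf‑catalysed ketalization protects the hindered C10 ketone without exchanging the acetonide and fixes C5 against epimerization.

Step 10
Reactants: 12 vinyl ketal
Product: 13 ring‑A diester (4α‑CO2Me in place of vinyl)
Conditions: O3, NaOH (2.5 M in MeOH), CH2Cl2, −78 °C
Reagents that add atoms: ozone [O-][O+]=O; methanol CO
Why: Ozonolysis in methanolic NaOH converts a terminal alkene directly into the methyl ester, here the only alkene in the molecule, giving the C19 ester on the α face without touching C4.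

Step 11
Reactants: 13 diester
Product: 14 ring‑A acid (5α‑CH2CO2H; C19 methyl ester kept)
Conditions: LiOH·H2O (1.2 equiv), THF/H2O, 0 °C → rt; then cold 0.5 M HCl to pH 4
Reagents that add atoms: lithium hydroxide [Li+].[OH-]
Why: Saponification should be selective for the unhindered acetate ester over the neopentyl, quaternary C19 methyl ester.

Step 12
Reactants: 15 3‑ethoxycyclohex‑2‑en‑1‑one; 16 3‑bromo‑1‑(trimethylsilyl)prop‑1‑yne
Product: 18 3‑[3‑(trimethylsilyl)prop‑2‑ynyl]cyclohex‑2‑en‑1‑one, via magnesium alkoxide 17 (not isolated)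
Conditions: Mg, HgCl2 (cat.), Et2O, 0 °C; add 15, −20 °C → rt; then 1 M HCl, rt
Reagents that add atoms: water O
Why: Stork–Danheiser sequence: the silyl‑substituted allenyl/propargyl Grignard reagent adds 1,2 to the vinylogous ester through its CH2 terminus (homopropargyl product), and acid hydrolysis with carbonyl transposition gives the 3‑substituted enone.

Step 13
Reactants: 18 enone
Product: 19 (S)‑3‑[3‑(trimethylsilyl)prop‑2‑ynyl]cyclohex‑2‑en‑1‑ol
Conditions: (R)‑2‑methyl‑CBS‑oxazaborolidine (20 mol%), BH3·SMe2, THF, −30 °C; MeOH quench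
Reagents that add atoms: none
Why: CBS 1,2‑reduction in which the alkene arm acts as the large group; the (R)‑catalyst should deliver the (S)‑allylic alcohol, whose C–O bond (the later C13–O) lies on the ring face that has to receive C6.

Step 14
Reactants: 14 ring‑A acid; 19 ring‑C alcohol
Product: 20 (S)‑3‑[3‑(trimethylsilyl)prop‑2‑ynyl]cyclohex‑2‑enyl ester of acid 14
Conditions: EDC·HCl, DMAP (cat.), CH2Cl2, 0 °C → rt
Reagents that add atoms: none
Why: Steglich esterification of an unhindered acetic acid with a secondary allylic alcohol proceeds with retention at the carbinol carbon.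

Step 15
Reactants: 20 allylic ester
Product: 23 Claisen acid (C8 quaternary with C6H(CO2H)–ring A and the silylpropargyl chain; C13=C14 alkene; C6 and C8 as in the target), via silyl ketene acetal 21 (not isolated), via trimethylsilyl ester 22 (not isolated)
Conditions: LDA, THF/DMPU (4:1), −78 °C; TMSCl; −78 → 60 °C; then aq. NH4Cl
Reagents that add atoms: none
Why: Ireland–Claisen rearrangement: the (Z)‑silyl ketene acetal formed in the dipolar solvent should react through the boat‑like transition state preferred by cyclohexenyl esters (ring‑A substituent and OSi both turned away from the ring), so the C13–O chirality is transferred suprafacially to the C8 quaternary centre and the ketene‑acetal geometry sets C6.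

Step 16
Reactants: 23 Claisen acid
Product: 24 2‑(trimethylsilyl)ethyl ester of 23
Conditions: 2‑(trimethylsilyl)ethanol, PPh3, DIAD, THF, 0 °C → rt
Reagents that add atoms: 2‑(trimethylsilyl)ethanol C[Si](C)(C)CCO
Why: Mitsunobu esterification alkylates the hindered carboxylate on oxygen with the activated primary alcohol, so neither C6 nor the crowded acyl carbon is attacked; the ester is fluoride‑labile for the last step.

Step 17
Reactants: 24 cyclohexene ester
Product: 25 enone (C12 ketone conjugated with C13=C14)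
Conditions: CrO3, 3,5‑dimethylpyrazole, CH2Cl2, −20 °C
Reagents that add atoms: chromium trioxide O=[Cr](=O)=O
Why: Chromium(VI)–dimethylpyrazole allylic oxidation converts the only allylic methylene (C12; the other allylic position is the quaternary C8) into the enone carbonyl.

Step 18
Reactants: 25 enone
Product: 26 α‑hydroxy ketone (C12 ketone, C13–OH, C14H2; C13 epimers)
Conditions: Mn(dpm)3 (10 mol%), PhSiH3, O2 (1 atm), i‑PrOH/CH2Cl2, 0 °C; then P(OEt)3
Reagents that add atoms: dioxygen O=O
Why: Mukaiyama‑type reductive α‑hydroxylation of an enone: hydrogen‑atom transfer to the β‑carbon C14 gives the C13 α‑keto radical, which is trapped by O2 and reduced to the alcohol, placing oxygen on C13 while the C13=C14 bond is saturated.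

Step 19
Reactants: 26 α‑hydroxy ketone
Product: 27 C13 tert‑butyldimethylsilyl ether of 26
Conditions: TBSOTf, 2,6‑lutidine, CH2Cl2, −78 °C
Reagents that add atoms: tert‑butyldimethylsilyl triflate CC(C)(C)[Si](C)(C)OS(=O)(=O)C(F)(F)F
Why: O‑silylation of the secondary alcohol at low temperature with a hindered base should leave the ketone unenolized.

Step 20
Reactants: 27 α‑silyloxy ketone
Product: 29 enone (C9=C11–C12=O) with C13–OTBS, via silyl enol ether 28 (not isolated)
Conditions: LDA, TMSCl, THF, −78 °C; then Pd(OAc)2, MeCN, rt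
Reagents that add atoms: none
Why: Kinetic deprotonation occurs at the C11 methylene rather than at the hindered, silyloxy‑bearing C13, and Saegusa oxidation of that enol ether introduces the C9=C11 double bond; doing this only after C13 is oxygenated keeps the two arms of ring C distinguishable and so preserves the C8 stereocentre.

Step 21
Reactants: 29 silylalkyne enone
Product: 30 terminal alkyne
Conditions: K2CO3, MeOH, 0 °C → rt
Reagents that add atoms: none
Why: Mild methanolysis of the alkynyl C–Si bond is selective over the silyl ether and the hindered esters and provides the terminal alkyne needed for the carbocyclization.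

Step 22
Reactants: 30 α′‑silyloxy enone
Product: 31 12,13‑bis(tert‑butyldimethylsilyloxy) diene (C9=C11–C12(OTBS)=C13(OTBS))
Conditions: TBSOTf, Et3N, CH2Cl2, 0 °C
Reagents that add atoms: tert‑butyldimethylsilyl triflate CC(C)(C)[Si](C)(C)OS(=O)(=O)C(F)(F)F
Why: Soft enolization can only occur toward C13 (C11 is vinylic and the γ‑carbon C8 is quaternary), so the cross‑conjugated silyl dienol ether forms as a single regioisomer.

Step 23
Reactants: 31 silyl dienol ether
Product: 32 bicyclo[3.2.1]octenone (ring D closed; C12 ketone, C9=C11, C13–OTBS, C16=CH2; ring A still as ketal and acetonide)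
Conditions: (JohnPhos)Au(MeCN)SbF6 (5 mol%), CH2Cl2/MeOH (10:1), rt
Reagents that add atoms: none
Why: Gold(I)‑catalysed Conia‑ene carbocyclization: the enol‑ether carbon C13 adds 5‑exo‑dig to the gold‑activated alkyne at C16, and protodeauration gives the exocyclic methylene and the bridgehead silyl ether; C13 is fixed because the two‑carbon bridge can only span the face of ring C opposite to C6.

Step 24
Reactants: 32 protected bicyclic enone
Product: 33 seco‑B keto diol (C10 ketone, 2β,3β‑diol, C19 methyl ester; ring C/D enone with C13–OTBS; C7 TMSE ester)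
Conditions: 1 M HCl, THF, rt
Reagents that add atoms: water O
Why: Dilute aqueous acid hydrolyses the ketal and the acetonide, while the tertiary silyl ether, the TMSE ester and the exocyclic alkene are stable under these conditions; C5 stays in its more stable equatorial configuration.

Step 25
Reactants: 33 seco‑B keto diol
Product: 35 pentacyclic lactone 12‑ketone (rings A–D and the 19,10‑lactone; C13–OTBS; C7 TMSE ester; 2β,3β‑diol), via samarium alkoxide 34 (not isolated)
Conditions: SmI2 (3 equiv), t‑BuOH (2 equiv), THF, −78 → 0 °C; aq. NH4Cl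
Reagents that add atoms: none
Why: SmI2 reduces the C10 ketone, activated by chelation of Sm(III) between its oxygen and the syn‑axial C19 ester, to a ketyl that adds 5‑exo‑trig to C9 of the C9=C11–C12=O enone; a second electron gives the C12 samarium enolate (protonated by t‑BuOH), and the C10 samarium alkoxide 34 then attacks the C19 methyl ester, expels methoxide and closes the γ‑lactone. The closest known reaction type is the SmI2 ketone–enone (ketyl–olefin) reductive cyclization with in‑situ lactonization of the samarium alkoxide onto a neighbouring ester. Ring B closes by 5‑exo‑trig radical addition (C9–C10) and the lactone by 5‑exo‑trig O‑acylation (O–C19); ring B is the last carbocycle and the lactone bridge follows in the same operation. C10 is controlled by the chelate, which holds the ketyl oxygen axial on the α face next to C19, so C9 must bond equatorially (trans A/B fusion, oxygen cis to C19 as lactonization requires); C9 is controlled by attack on the enone face of the one‑carbon bridge C14, anti to the C15–C16 bridge (H‑9 β). The step needs C–C coupling to win over simple reduction of either carbonyl and needs the 13‑silyloxy group to survive: the chelated γ‑keto ester is the most easily reduced site, the intramolecular 5‑exo addition to an activated alkene is fast, and the bridgehead C13–O bond lies near the nodal plane of the C12 carbonyl, so it should not be expelled.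

Step 26
Reactants: 35 12‑ketone
Product: 36 12α‑alcohol (C13–OTBS, C7 TMSE ester)
Conditions: NaBH4, MeOH/CH2Cl2, −20 °C
Reagents that add atoms: none
Why: Hydride reduction of the C12 ketone should come from the β face, because the α (axial) trajectory is blocked by the syn‑axial C9–C10 bond and ring A, giving the axial 12α‑alcohol cis to the 13‑oxygen; the lactone and the esters are inert at this temperature.

Step 27
Reactants: 36 protected tetraol ester
Product: 37 target acid
Conditions: TBAF (5 equiv), AcOH (3 equiv), THF, rt → 45 °C; acidify to pH 3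
Reagents that add atoms: none
Why: Buffered fluoride removes the tertiary silyl ether and fragments the 2‑(trimethylsilyl)ethyl ester (to ethylene and the carboxylate) in one operation, avoiding the aqueous hydroxide that would risk retro‑aldol epimerization at C3.

**Compound list**

1 | cyclohexa‑1,4‑diene | C1=CCC=CC1 | starting material
2 | cis‑cyclohex‑4‑ene‑1,2‑diol (meso) | O[C@H]1CC=CC[C@H]1O | intermediate
3 | cis‑4,5‑(isopropylidenedioxy)cyclohexene (meso) | C1=CC[C@H]2OC(C)(C)O[C@H]2C1 | intermediate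
4 | meso epoxide of 3, oxirane anti to the dioxolane | O1[C@@H]2C[C@H]3OC(C)(C)O[C@H]3C[C@H]12 | intermediate
5 | (1S,4R,5S)‑4,5‑(isopropylidenedioxy)cyclohex‑2‑en‑1‑ol | O[C@@H]1C=C[C@H]2OC(C)(C)O[C@H]2C1 | intermediate
6 | (4R,5S)‑4,5‑(isopropylidenedioxy)cyclohex‑2‑en‑1‑one | O=C1C=C[C@H]2OC(C)(C)O[C@H]2C1 | intermediate
7 | trimethylsilyl enol ether of the 3‑methyl adduct of 6 (methyl anti to the acetonide) | C[Si](C)(C)OC1=C[C@H](C)[C@H]2OC(C)(C)O[C@H]2C1 | intermediate
8 | (4R,5S)‑3‑methyl‑4,5‑(isopropylidenedioxy)cyclohex‑2‑en‑1‑one | O=C1C=C(C)[C@H]2OC(C)(C)O[C@H]2C1 | intermediate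
9 | ring‑A silyl enol ether (C10–OTMS, C5=C10; 4β‑Me, 4α‑vinyl; 2β,3β‑acetonide) | C[Si](C)(C)OC1=C[C@](C)(C=C)[C@H]2OC(C)(C)O[C@H]2C1 | intermediate
10 | lithium enolate corresponding to 9 | [Li+].[O-]C1=C[C@](C)(C=C)[C@H]2OC(C)(C)O[C@H]2C1 | intermediate
11 | ring‑A keto ester (C10 ketone; 5α‑CH2CO2Me; 4β‑Me, 4α‑vinyl; 2β,3β‑acetonide) | COC(=O)C[C@H]1C(=O)C[C@@H]2OC(C)(C)O[C@@H]2[C@@]1(C)C=C | intermediate
12 | C10 ethylene ketal of 11 | COC(=O)C[C@H]1C2(OCCO2)C[C@@H]3OC(C)(C)O[C@@H]3[C@@]1(C)C=C | intermediate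
13 | ring‑A diester (4α‑CO2Me, 5α‑CH2CO2Me) | COC(=O)C[C@H]1C2(OCCO2)C[C@@H]3OC(C)(C)O[C@@H]3[C@@]1(C)C(=O)OC | intermediate
14 | ring‑A acid (5α‑CH2CO2H, 4α‑CO2Me, 4β‑Me, C10 ketal, 2β,3β‑acetonide) | OC(=O)C[C@H]1C2(OCCO2)C[C@@H]3OC(C)(C)O[C@@H]3[C@@]1(C)C(=O)OC | intermediate
15 | 3‑ethoxycyclohex‑2‑en‑1‑one | CCOC1=CC(=O)CCC1 | starting material
16 | 3‑bromo‑1‑(trimethylsilyl)prop‑1‑yne | C[Si](C)(C)C#CCBr | starting material
17 | bromomagnesium alkoxide of 3‑ethoxy‑1‑[3‑(trimethylsilyl)prop‑2‑ynyl]cyclohex‑2‑en‑1‑ol | CCOC1=CC(O[Mg]Br)(CC#C[Si](C)(C)C)CCC1 | intermediate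
18 | 3‑[3‑(trimethylsilyl)prop‑2‑ynyl]cyclohex‑2‑en‑1‑one | O=C1C=C(CC#C[Si](C)(C)C)CCC1 | intermediate
19 | (S)‑3‑[3‑(trimethylsilyl)prop‑2‑ynyl]cyclohex‑2‑en‑1‑ol | O[C@@H]1C=C(CC#C[Si](C)(C)C)CCC1 | intermediate
20 | ester of acid 14 with alcohol 19 | C[Si](C)(C)C#CCC1=C[C@@H](OC(=O)C[C@H]2C3(OCCO3)C[C@@H]4OC(C)(C)O[C@@H]4[C@@]2(C)C(=O)OC)CCC1 | intermediate
21 | (Z)‑trimethylsilyl ketene acetal of 20 | C[Si](C)(C)C#CCC1=C[C@@H](O/C(O[Si](C)(C)C)=C/[C@H]2C3(OCCO3)C[C@@H]4OC(C)(C)O[C@@H]4[C@@]2(C)C(=O)OC)CCC1 | intermediate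
22 | trimethylsilyl ester of acid 23 | C[Si](C)(C)C#CC[C@@]1(C=CCCC1)[C@@H](C(=O)O[Si](C)(C)C)[C@H]2C3(OCCO3)C[C@@H]4OC(C)(C)O[C@@H]4[C@@]2(C)C(=O)OC | intermediate
23 | Claisen acid (C6–C8 bond, C8 quaternary, C13=C14) | C[Si](C)(C)C#CC[C@@]1(C=CCCC1)[C@@H](C(=O)O)[C@H]2C3(OCCO3)C[C@@H]4OC(C)(C)O[C@@H]4[C@@]2(C)C(=O)OC | intermediate
24 | 2‑(trimethylsilyl)ethyl ester of 23 | C[Si](C)(C)C#CC[C@@]1(C=CCCC1)[C@@H](C(=O)OCC[Si](C)(C)C)[C@H]2C3(OCCO3)C[C@@H]4OC(C)(C)O[C@@H]4[C@@]2(C)C(=O)OC | intermediate
25 | enone (C12 ketone, C13=C14) | C[Si](C)(C)C#CC[C@@]1(C=CC(=O)CC1)[C@@H](C(=O)OCC[Si](C)(C)C)[C@H]2C3(OCCO3)C[C@@H]4OC(C)(C)O[C@@H]4[C@@]2(C)C(=O)OC | intermediate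
26 | 13‑hydroxy‑12‑ketone (C13 epimers) | C[Si](C)(C)C#CC[C@@]1(CC(O)C(=O)CC1)[C@@H](C(=O)OCC[Si](C)(C)C)[C@H]2C3(OCCO3)C[C@@H]4OC(C)(C)O[C@@H]4[C@@]2(C)C(=O)OC | intermediate
27 | 13‑(tert‑butyldimethylsilyloxy)‑12‑ketone (C13 epimers) | C[Si](C)(C)C#CC[C@@]1(CC(O[Si](C)(C)C(C)(C)C)C(=O)CC1)[C@@H](C(=O)OCC[Si](C)(C)C)[C@H]2C3(OCCO3)C[C@@H]4OC(C)(C)O[C@@H]4[C@@]2(C)C(=O)OC | intermediate
28 | C12 trimethylsilyl enol ether (C11=C12) of 27 | C[Si](C)(C)C#CC[C@@]1(CC(O[Si](C)(C)C(C)(C)C)C(O[Si](C)(C)C)=CC1)[C@@H](C(=O)OCC[Si](C)(C)C)[C@H]2C3(OCCO3)C[C@@H]4OC(C)(C)O[C@@H]4[C@@]2(C)C(=O)OC | intermediate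
29 | enone (C9=C11–C12=O) with C13–OTBS and silylalkyne | C[Si](C)(C)C#CC[C@@]1(CC(O[Si](C)(C)C(C)(C)C)C(=O)C=C1)[C@@H](C(=O)OCC[Si](C)(C)C)[C@H]2C3(OCCO3)C[C@@H]4OC(C)(C)O[C@@H]4[C@@]2(C)C(=O)OC | intermediate
30 | terminal alkyne corresponding to 29 | C#CC[C@@]1(CC(O[Si](C)(C)C(C)(C)C)C(=O)C=C1)[C@@H](C(=O)OCC[Si](C)(C)C)[C@H]2C3(OCCO3)C[C@@H]4OC(C)(C)O[C@@H]4[C@@]2(C)C(=O)OC | intermediate
31 | 12,13‑bis(tert‑butyldimethylsilyloxy) diene | C#CC[C@@]1(CC(O[Si](C)(C)C(C)(C)C)=C(O[Si](C)(C)C(C)(C)C)C=C1)[C@@H](C(=O)OCC[Si](C)(C)C)[C@H]2C3(OCCO3)C[C@@H]4OC(C)(C)O[C@@H]4[C@@]2(C)C(=O)OC | intermediate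
32 | bicyclo[3.2.1]octenone with rings C/D complete (ring A as ketal/acetonide) | C=C1C[C@]2(C=CC(=O)[C@]1(O[Si](C)(C)C(C)(C)C)C2)[C@@H](C(=O)OCC[Si](C)(C)C)[C@H]3C4(OCCO4)C[C@@H]5OC(C)(C)O[C@@H]5[C@@]3(C)C(=O)OC | intermediate
33 | seco‑B keto diol (C10 ketone, 2β,3β‑diol, C19 methyl ester) | C=C1C[C@]2(C=CC(=O)[C@]1(O[Si](C)(C)C(C)(C)C)C2)[C@@H](C(=O)OCC[Si](C)(C)C)[C@H]3C(=O)C[C@H](O)[C@H](O)[C@@]3(C)C(=O)OC | intermediate
34 | C10 samarium(III) alkoxide after C9–C10 bond formation | C=C1C[C@]23C[C@@]1(O[Si](C)(C)C(C)(C)C)C(=O)C[C@H]2[C@]2(O[Sm](I)I)C[C@H](O)[C@H](O)[C@@](C)(C(=O)OC)[C@H]2[C@@H]3C(=O)OCC[Si](C)(C)C | intermediate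
35 | pentacyclic 19,10‑lactone 12‑ketone (C13–OTBS, C7 TMSE ester) | C=C1C[C@]23C[C@@]1(O[Si](C)(C)C(C)(C)C)C(=O)C[C@H]2[C@@]12C[C@H](O)[C@H](O)[C@@](C)(C(=O)O1)[C@H]2[C@@H]3C(=O)OCC[Si](C)(C)C | intermediate
36 | 12α‑alcohol (C13–OTBS, C7 TMSE ester) | C=C1C[C@]23C[C@@]1(O[Si](C)(C)C(C)(C)C)[C@@H](O)C[C@H]2[C@@]12C[C@H](O)[C@H](O)[C@@](C)(C(=O)O1)[C@H]2[C@@H]3C(=O)OCC[Si](C)(C)C | intermediate
37 | CNP0191054.1 (2β,3β,12α,13‑tetrahydroxy C19‑gibberellin 7‑acid) | C=C1C[C@]23C[C@@]1(O)[C@@H](O)C[C@H]2[C@@]12C[C@H](O)[C@H](O)[C@@](C)(C(=O)O1)[C@H]2[C@@H]3C(=O)O | target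

**Step count and risks**

Total step count: 27. Longest linear sequence: 25 steps (steps 1–11, then 14–27); steps 12–13 are the short branch.

Steps most likely to fail:

Step 25 (key step). Simple reduction of the enone or of the ketone may outrun C–C bond formation, or facial control at C10 may be insufficient and give a cis‑fused hydroxy ester that cannot lactonize. Fallback (cationic instead of radical closure): it sets out from 32. Luche reduction (NaBH4, CeCl3, MeOH, −40 °C) should attack the still unencumbered α face of the enone and give the equatorial 12β‑allylic alcohol F1, whose axial C12–H lies on the C14 face. Dilute HCl in THF then frees the C10 ketone and the diol to give keto triol F2. Excess Me2AlCl (CH2Cl2, −78 → 0 °C) is expected to trigger an intramolecular carbonyl‑ene reaction in which C9 bonds to the activated C10 carbonyl while the syn‑axial C12 hydrogen is transferred to oxygen; the resulting C12 enol tautomerizes to the ketone and the C10 aluminium alkoxide lactonizes onto C19. The fallback comes back to the route at 35.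

Step 23. Protodesilylation of the crowded, doubly oxygenated enol ether or hydration of the alkyne may be faster than 5‑exo‑dig attack by the fully substituted C13. Fallback (palladium enolate alkenylation instead of π‑acid catalysis): it sets out from 30. Markovnikov hydroiodination of the terminal alkyne (B‑iodo‑9‑BBN, then AcOH) gives the 2‑iodoallyl enone F3. Intramolecular palladium‑catalysed ketone α‑alkenylation (Pd(PPh3)4, PhOK, THF, reflux) then joins C13, the only enolizable position, to C16. The fallback comes back to the route at 32.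

Step 18. Hydrogen‑atom transfer to the hindered C14 may be slow, or the α‑keto radical may be reduced to the saturated ketone instead of being trapped by oxygen. Fallback (enol‑ether oxidation instead of radical oxygenation): it sets out from 25. Rhodium‑catalysed 1,4‑hydrosilylation ((Ph3P)3RhCl, Et3SiH, benzene, 50 °C) gives the regiodefined triethylsilyl enol ether F4. Rubottom oxidation (mCPBA, NaHCO3, CH2Cl2, 0 °C) with acidic methanol work‑up then delivers the C13 alcohol. The fallback comes back to the route at 26.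

Further compounds

F1 | step 25 | 12β‑allylic alcohol from 1,2‑reduction of 32 | C=C1C[C@]2(C=C[C@@H](O)[C@]1(O[Si](C)(C)C(C)(C)C)C2)[C@@H](C(=O)OCC[Si](C)(C)C)[C@H]3C4(OCCO4)C[C@@H]5OC(C)(C)O[C@@H]5[C@@]3(C)C(=O)OC
F2 | step 25 | keto triol (C10 ketone, 2β,3β‑diol, 12β‑allylic alcohol) | C=C1C[C@]2(C=C[C@@H](O)[C@]1(O[Si](C)(C)C(C)(C)C)C2)[C@@H](C(=O)OCC[Si](C)(C)C)[C@H]3C(=O)C[C@H](O)[C@H](O)[C@@]3(C)C(=O)OC
F3 | step 23 | 2‑iodoallyl enone (C13 epimers) | C=C(I)C[C@@]1(CC(O[Si](C)(C)C(C)(C)C)C(=O)C=C1)[C@@H](C(=O)OCC[Si](C)(C)C)[C@H]2C3(OCCO3)C[C@@H]4OC(C)(C)O[C@@H]4[C@@]2(C)C(=O)OC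
F4 | step 18 | C12 triethylsilyl enol ether (C12=C13) | C[Si](C)(C)C#CC[C@@]1(CC=C(O[Si](CC)(CC)CC)CC1)[C@@H](C(=O)OCC[Si](C)(C)C)[C@H]2C3(OCCO3)C[C@@H]4OC(C)(C)O[C@@H]4[C@@]2(C)C(=O)OC
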